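**Strategy.** The trans-decalin is disconnected at the C5–C10 ring-fusion bond and at C8–C9 (labdane numbering), which opens rings A and B into an acyclic triene. Its type 1 intramolecular Diels–Alder reaction (C9=C10 enone activated by a C11 ketone, C5=C6–C7=C8 diene, C1–C4 tether) closes both rings and sets C5, C8, C9 and C10 in one operation. It exploits the C2 carbinol of ring A: flanked by the C4 gem-dimethyl and C10 methyl groups, it must sit equatorial in the chair-like tether and so relays absolute configuration. C2 comes from (S)-epichlorohydrin, C13 from (R)-3-methylglutarate. The C6=C7 olefin is then moved to C7=C8 and the (Z)-coumarate attached without protecting groups.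

Key step: step 8

Remark: atom labels follow labdane numbering (ring A: C1–C5 and C10; ring B: C5–C10; side chain C11–C16; C17 on C8; C18 and C19 on C4; C20 on C10); the δ-hydroxy ketones 17 and 19 are drawn in their open forms.

**Step 1**
Reactants: 1 (S)-epichlorohydrin; 2 isobutyronitrile
Product: 4 (S)-2,2-dimethyl-3-(oxiran-2-yl)propanenitrile, via lithium chlorohydrin alkoxide 3 (not isolated)
Conditions: LiN(iPr)2, THF, −78 °C; then 1, −78 °C → rt
Reagents that add atoms: none
Why: α-Alkylation of the lithiated nitrile by epoxide opening at the CH2 terminus of 1, followed by re-closure of alkoxide 3 onto the CH2Cl carbon; the C2–O bond is never broken, so (S)-1 should deliver (S)-4 together with the quaternary C4.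

**Step 2**
Reactants: 4 (S)-2,2-dimethyl-3-(oxiran-2-yl)propanenitrile
Product: 6 (S)-2,2-dimethyl-3-(oxiran-2-yl)propanal, via N-aluminio aldimine 5 (not isolated)
Conditions: iBu2AlH, CH2Cl2, −78 °C; aq. KNaC4H4O6, 0 °C → rt
Reagents that add atoms: water, O
Why: Partial hydride reduction of a nitrile stops at aldimine 5, which hydrolyses on work-up; the epoxide is inert at −78 °C and the aldehyde has no α-hydrogen.

**Step 3**
Reactants: 6 (S)-2,2-dimethyl-3-(oxiran-2-yl)propanal; 7 diethyl (E)-but-2-en-1-ylphosphonate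
Product: 8 (S)-2-[(3E,5E)-2,2-dimethylhepta-3,5-dien-1-yl]oxirane
Conditions: 7, n-BuLi, THF, −78 °C; then 6, DMPU, −78 °C → rt
Reagents that add atoms: none
Why: Horner–Wadsworth–Emmons olefination with an allylic phosphonate carbanion (α-attack, then elimination of phosphate) should form the new C5=C6 bond E-selectively, while the C7=C8 geometry is carried from 7.

**Step 4**
Reactants: 8 (S)-2-[(3E,5E)-2,2-dimethylhepta-3,5-dien-1-yl]oxirane
Product: 9 (4R,7E,9E)-6,6-dimethylundeca-7,9-dien-1-yn-4-ol
Conditions: LiC≡CH·H2NCH2CH2NH2, DMSO, rt; H2O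
Reagents that add atoms: lithium acetylide–ethylenediamine complex, [Li+].[C-]#C.NCCN
Why: SN2 opening of the terminal epoxide by acetylide at the unhindered C1 leaves the C2 stereocentre untouched.

**Step 5**
Reactants: 9 (4R,7E,9E)-6,6-dimethylundeca-7,9-dien-1-yn-4-ol
Product: 11 (1E,4S,7E,9E)-1-iodo-2,6,6-trimethylundeca-1,7,9-trien-4-ol, via alkenylalane 10 (not isolated)
Conditions: AlMe3 (3 equiv), Cp2ZrCl2 (0.3 equiv), CH2Cl2, 0 °C → rt; then I2, THF, −30 °C; aq. KNaC4H4O6, Na2S2O3
Reagents that add atoms: trimethylaluminium, C[Al](C)C; iodine, II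
Why: Negishi zirconium-catalysed carboalumination is a syn methylalumination that places methyl on C10 and aluminium on C9 (the hydroxyl is carried as its aluminium alkoxide), and iodinolysis occurs with retention to give the (E)-iodide.

**Step 6**
Reactants: 12 methyl hydrogen (R)-3-methylglutarate
Product: 14 (R)-4-methyloxan-2-one, via hydroxy ester 13 (not isolated)
Conditions: BH3·SMe2, THF, 0 °C → rt; MeOH; then TsOH·H2O (cat.), toluene, 50 °C
Reagents that add atoms: none
Why: Borane reduces the carboxylic acid chemoselectively beside the methyl ester, and hydroxy ester 13 lactonises under acid catalysis; C13 is not touched.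

**Step 7**
Reactants: 11 (1E,4S,7E,9E)-1-iodo-2,6,6-trimethylundeca-1,7,9-trien-4-ol; 14 (R)-4-methyloxan-2-one
Product: 17 (3R,6E,9R,12E,14E)-1,9-dihydroxy-3,7,11,11-tetramethylhexadeca-6,12,14-trien-5-one, via dilithio species 15 (not isolated), via lithium lactolate 16 (not isolated)
Conditions: t-BuLi (3.1 equiv), Et2O, −78 °C; then 14, −78 °C; AcOH, −78 °C
Reagents that add atoms: none
Why: Iodine–lithium exchange proceeds with retention of alkene geometry, and the alkenyllithium should add only once to the lactone carbonyl because lactolate 16 persists at −78 °C; acidic quench releases the δ-hydroxy (E)-enone.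

**Step 8**
Reactants: 17 (3R,6E,9R,12E,14E)-1,9-dihydroxy-3,7,11,11-tetramethylhexadeca-6,12,14-trien-5-one
Product: 19 (13R)-2α,15-dihydroxy-8αH-labd-6-en-11-one, via aluminium alkoxide 18 (not isolated)
Conditions: Me2AlCl (3.5 equiv), CH2Cl2, −78 → 0 °C; aq. KNaC4H4O6
Reagents that add atoms: none
Why: Type 1 intramolecular Diels–Alder reaction of a 1,7,9-decatriene: after both hydroxyls have become chloro(methyl)aluminium alkoxides (18), further Me2AlCl complexes the C11 ketone and the C9=C10 enone adds across the C5=C6–C7=C8 diene in a concerted, asynchronous [4+2] process in which the C5–C10 bond is the more advanced. The closest known reaction type is the Lewis acid-promoted cycloaddition of terminally activated (E)-decatrienones to trans-octalins. Ring A closes as the six-membered tether ring through the C5–C10 bond alone, ring B as the cycloaddition ring through C5–C10 plus C8–C9, in the fused mode with the tether anti and the ketone endo. The trans C5/C10 fusion follows from that endo geometry, the 9β side chain from the (E)-enone (C11 cis to C20, trans to C1), the 8β-methyl from the (E,E)-diene, and the absolute sense from C2, whose oxygen must be equatorial in the chair-like tether because on the other diene face it would be 1,3-diaxial to both the axial C4 methyl and the C10 methyl. The step needs endo over exo selectivity and a single diene face; ketone–aluminium complexation and the C2/C4/C10 substitution pattern should secure them, and the C4 gem-dimethyl group (Thorpe–Ingold effect) helps the rate.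

**Step 9**
Reactants: 19 (13R)-2α,15-dihydroxy-8αH-labd-6-en-11-one
Product: 21 (13S)-8αH-labd-6-ene-2α,15-diol, via hydrazone 20 (not isolated)
Conditions: N2H4·H2O, KOH, HO(CH2)2O(CH2)2OH, 130 °C then 200 °C, under N2
Reagents that add atoms: none
Why: Wolff–Kishner reduction in the Huang-Minlon procedure: hydrazone 20 loses dinitrogen under KOH at 200 °C to leave the C11 methylene, while the free hydroxyls and the isolated olefin are inert and no stereocentre is affected.

**Step 10**
Reactants: 21 (13S)-8αH-labd-6-ene-2α,15-diol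
Product: 22 (2S,5S,9S,10S,13S)-labd-7-ene-2,15-diol
Conditions: RhCl3·3H2O (10 mol %), EtOH, 75 °C
Reagents that add atoms: none
Why: Rhodium hydride-mediated olefin isomerisation (hydrometalation/β-hydride elimination on the open α face): the accessible 8α-H should be removed in preference to 5α-H, which is flanked by two quaternary carbons, and the trisubstituted C7=C8 olefin, which also relieves the 1,3-diaxial C17/C20 interaction, should re-insert only slowly.

**Step 11**
Reactants: 23 (Z)-3-iodoacrylic acid; 24 4-hydroxyphenylboronic acid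
Product: 25 (Z)-3-(4-hydroxyphenyl)prop-2-enoic acid
Conditions: Pd(OAc)2 (2 mol %), K2CO3, H2O/MeCN, rt, dark; then aq. HCl, 0 °C
Reagents that add atoms: none
Why: Suzuki–Miyaura coupling of the (Z)-alkenyl iodide proceeds with retention of configuration, and the carboxylate form of 23 is too poor a Michael acceptor for phenoxide addition–elimination to compete.

**Step 12**
Reactants: 22 (2S,5S,9S,10S,13S)-labd-7-ene-2,15-diol; 25 (Z)-3-(4-hydroxyphenyl)prop-2-enoic acid
Product: 26 (2S,5S,9S,10S,13S)-2-hydroxylabd-7-en-15-yl (Z)-3-(4-hydroxyphenyl)prop-2-enoate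
Conditions: PPh3, iPrO2CN=NCO2iPr, THF, 0 °C → rt, dark
Reagents that add atoms: none
Why: Mitsunobu esterification: the carboxylic acid, far more acidic than the phenol, is the pronucleophile and displaces the activated primary C15 oxygen; the C2 hydroxyl between two neopentyl-type carbons should stay untouched, and the Z geometry is kept because the acid reacts only as a nucleophile.

**Compound list**
1 | (S)-epichlorohydrin, (2S)-2-(chloromethyl)oxirane | ClC[C@@H]1CO1 | starting material
2 | isobutyronitrile | CC(C)C#N | starting material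
3 | lithium (2S)-1-chloro-4-cyano-4-methylpentan-2-olate | N#CC(C)(C)C[C@H]([O-])CCl.[Li+] | intermediate
4 | (S)-2,2-dimethyl-3-(oxiran-2-yl)propanenitrile | N#CC(C)(C)C[C@H]1CO1 | intermediate
5 | N-(diisobutylaluminio) aldimine of 6 | CC(C)C[Al](CC(C)C)N=CC(C)(C)C[C@H]1CO1 | intermediate
6 | (S)-2,2-dimethyl-3-(oxiran-2-yl)propanal | O=CC(C)(C)C[C@H]1CO1 | intermediate
7 | diethyl (E)-but-2-en-1-ylphosphonate | CCOP(=O)(C/C=C/C)OCC | starting material
8 | (S)-2-[(3E,5E)-2,2-dimethylhepta-3,5-dien-1-yl]oxirane | C/C=C/C=C/C(C)(C)C[C@H]1CO1 | intermediate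
9 | (4R,7E,9E)-6,6-dimethylundeca-7,9-dien-1-yn-4-ol | C#CC[C@@H](O)CC(C)(C)/C=C/C=C/C | intermediate
10 | (E)-alkenyl(dimethyl)alane of 9, O-dimethylaluminium alkoxide (Me and Al cis) | C[Al](C)/C=C(\C)C[C@@H](O[Al](C)C)CC(C)(C)/C=C/C=C/C | intermediate
11 | (1E,4S,7E,9E)-1-iodo-2,6,6-trimethylundeca-1,7,9-trien-4-ol | I/C=C(\C)C[C@@H](O)CC(C)(C)/C=C/C=C/C | intermediate
12 | methyl hydrogen (R)-3-methylglutarate | COC(=O)C[C@H](C)CC(=O)O | starting material
13 | methyl (R)-5-hydroxy-3-methylpentanoate | COC(=O)C[C@H](C)CCO | intermediate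
14 | (R)-4-methyloxan-2-one | O=C1C[C@H](C)CCO1 | intermediate
15 | dilithio species from 11 (C1-lithio, lithium alkoxide) | [Li]/C=C(\C)C[C@@H](O[Li])CC(C)(C)/C=C/C=C/C | intermediate
16 | lithium lactolate (adduct of 15 and 14) | [Li]OC1(/C=C(\C)C[C@@H](O[Li])CC(C)(C)/C=C/C=C/C)C[C@H](C)CCO1 | intermediate
17 | (3R,6E,9R,12E,14E)-1,9-dihydroxy-3,7,11,11-tetramethylhexadeca-6,12,14-trien-5-one | OCC[C@@H](C)CC(=O)/C=C(\C)C[C@@H](O)CC(C)(C)/C=C/C=C/C | intermediate
18 | bis[chloro(methyl)aluminium] alkoxide of 17 | C[Al](Cl)OCC[C@@H](C)CC(=O)/C=C(\C)C[C@@H](O[Al](C)Cl)CC(C)(C)/C=C/C=C/C | intermediate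
19 | (13R)-2α,15-dihydroxy-8αH-labd-6-en-11-one (5α-H, 9α-H, 10β-methyl, 17-methyl β, trans-fused) | C[C@H]1C=C[C@H]2C(C)(C)C[C@H](O)C[C@]2(C)[C@H]1C(=O)C[C@H](C)CCO | intermediate
20 | C11 hydrazone of 19 | C[C@H]1C=C[C@H]2C(C)(C)C[C@H](O)C[C@]2(C)[C@H]1C(=NN)C[C@H](C)CCO | intermediate
21 | (13S)-8αH-labd-6-ene-2α,15-diol (17-methyl β) | C[C@H]1C=C[C@H]2C(C)(C)C[C@H](O)C[C@]2(C)[C@H]1CC[C@H](C)CCO | intermediate
22 | (2S,5S,9S,10S,13S)-labd-7-ene-2,15-diol (2α-OH) | CC1=CC[C@H]2C(C)(C)C[C@H](O)C[C@]2(C)[C@H]1CC[C@H](C)CCO | intermediate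
23 | (Z)-3-iodoacrylic acid | OC(=O)/C=C\I | starting material
24 | 4-hydroxyphenylboronic acid | OB(O)c1ccc(O)cc1 | starting material
25 | (Z)-3-(4-hydroxyphenyl)prop-2-enoic acid, (Z)-p-coumaric acid | OC(=O)/C=C\c1ccc(O)cc1 | intermediate
26 | (2S,5S,9S,10S,13S)-2-hydroxylabd-7-en-15-yl (Z)-3-(4-hydroxyphenyl)prop-2-enoate | CC1=CC[C@H]2C(C)(C)C[C@H](O)C[C@]2(C)[C@H]1CC[C@H](C)CCOC(=O)/C=C\c1ccc(O)cc1 | target

**Step count and risks**

Total step count: 12. Longest linear sequence: 10 (steps 1, 2, 3, 4, 5, 7, 8, 9, 10, 12).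

Steps most likely to fail:

1. Step 8. The cycloaddition may lose its endo preference (cis-fused product), the ketone may be withdrawn as an unreactive aluminium lactolate with the C15 alkoxide, or the Lewis acid may ionise and oligomerise the diene. Fallback (sets out from 17, returns at 19): the δ-hydroxy ketone is closed with MeOH, HC(OMe)3 and pyridinium p-toluenesulfonate to the cyclic methyl ketal (4R)-2-methoxy-4-methyl-2-alkenyloxane F1. Catalytic Me3SiOTf in CH2Cl2 at −78 °C ionises it to a 2-alkenyl oxocarbenium ion, an allyl-cation dienophile that should undergo the cationic intramolecular Diels–Alder reaction through the same chair-like tether. Aqueous acid work-up hydrolyses the ketal of the adduct back to hydroxy ketone 19.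

2. Step 10. The double bond may migrate beyond C7=C8 to the tetrasubstituted C8=C9 position, or towards C5, giving positional mixtures. Fallback (sets out from 21, returns at 22):
   - Both hydroxyls are silylated (tBuMe2SiCl, imidazole) to the bis(silyl ether) F2.
   - Hydroboration–oxidation (BH3·THF, then NaOH/H2O2) should place boron on the less hindered C7 from the α face and give the 7α-alcohol F3.
   - Dess–Martin oxidation gives the 7-ketone F4.
   - Enolisation under equilibrating conditions (Tf2O, 2,6-di-tert-butyl-4-methylpyridine) should go towards C8, where it removes the axial 17-methyl, and give the enol triflate F5.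
   - Reductive detriflation (Pd(OAc)2, PPh3, Bu3N, HCO2H) gives the olefin F6 with the double bond fixed at C7=C8.
   - HF·pyridine returns diol 22.

3. Step 12. The Z-enoate may isomerise to E through reversible conjugate addition of the phosphine, and the phenol may be O-alkylated in competition with ester formation. Fallback (sets out from 22, returns at 26): carbodiimide esterification of the primary hydroxyl with (Z)-3-iodoacrylic acid 23 (iPrN=C=NiPr, catalytic 4-(dimethylamino)pyridine, CH2Cl2, 0 °C) gives the (Z)-iodoacrylate F7. Suzuki–Miyaura coupling with 24 (Pd(PPh3)4, NaHCO3, aqueous 1,2-dimethoxyethane, rt, dark) then forms the aryl–alkenyl bond with retention and delivers 26; acid 25 is not needed on this path.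

**Further compounds**
F1 | step 8 | (4R)-2-methoxy-4-methyl-2-[(1E,4R,7E,9E)-4-hydroxy-2,6,6-trimethylundeca-1,7,9-trien-1-yl]oxane | COC1(/C=C(\C)C[C@@H](O)CC(C)(C)/C=C/C=C/C)C[C@H](C)CCO1
F2 | step 10 | (13S)-2α,15-bis(tert-butyldimethylsilyloxy)-8αH-labd-6-ene | C[C@H]1C=C[C@H]2C(C)(C)C[C@H](O[Si](C)(C)C(C)(C)C)C[C@]2(C)[C@H]1CC[C@H](C)CCO[Si](C)(C)C(C)(C)C
F3 | step 10 | (13S)-2α,15-bis(tert-butyldimethylsilyloxy)-8αH-labdan-7α-ol | C[C@H]1[C@H](O)C[C@H]2C(C)(C)C[C@H](O[Si](C)(C)C(C)(C)C)C[C@]2(C)[C@H]1CC[C@H](C)CCO[Si](C)(C)C(C)(C)C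
F4 | step 10 | (13S)-2α,15-bis(tert-butyldimethylsilyloxy)-8αH-labdan-7-one | C[C@H]1C(=O)C[C@H]2C(C)(C)C[C@H](O[Si](C)(C)C(C)(C)C)C[C@]2(C)[C@H]1CC[C@H](C)CCO[Si](C)(C)C(C)(C)C
F5 | step 10 | (13S)-2α,15-bis(tert-butyldimethylsilyloxy)labd-7-en-7-yl trifluoromethanesulfonate | CC1=C(OS(=O)(=O)C(F)(F)F)C[C@H]2C(C)(C)C[C@H](O[Si](C)(C)C(C)(C)C)C[C@]2(C)[C@H]1CC[C@H](C)CCO[Si](C)(C)C(C)(C)C
F6 | step 10 | (13S)-2α,15-bis(tert-butyldimethylsilyloxy)labd-7-ene | CC1=CC[C@H]2C(C)(C)C[C@H](O[Si](C)(C)C(C)(C)C)C[C@]2(C)[C@H]1CC[C@H](C)CCO[Si](C)(C)C(C)(C)C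
F7 | step 12 | (2S,5S,9S,10S,13S)-2-hydroxylabd-7-en-15-yl (Z)-3-iodoprop-2-enoate | CC1=CC[C@H]2C(C)(C)C[C@H](O)C[C@]2(C)[C@H]1CC[C@H](C)CCOC(=O)/C=C\I
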